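The numbers of this flask are those of an exercise; the result is computed.

Time came first: with 2.5 min on the clock, I wanted to know whether this flask would be read after a finished contest or in the middle of one.

starting material 0.27 M; gas phase 43 mM (held); protic impurity 0.270 M; catalyst 22 mM; added ligand 42 mM; time 2.5 min

1. the product standing at 2.5 min, as a percentage of the starting material charged
2. the change that raises the amount of product at 2.5 min, in percent of the starting material charged most ("none" if none brings more than 2 percentage points) (alpha / epsilon / zeta / none)
3. amount of product at 2.5 min, in percent of the starting material charged, after zeta

- alpha: doubling the saturation concentration of gas phase, all else as stated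
- epsilon: doubling the transfer coefficient of step 1, all else as stated
- zeta: doubling the amount of catalyst, all else as stated

- at the start none of the gas is dissolved
- run time (flask): 2.5 min

    gas phase ⇌ dissolved gas, rate k1*(csat - [dissolved gas]) (k1 = 1.33 /s, csat = 43 mM)
    starting material + dissolved gas + catalyst → catalyst + product (k2 = 28.5 /M²/s)
    catalyst + added ligand ⇌ idle complex, settled at all times (K3 = 183 /M)
    starting material + protic impurity → quenched substrate (k4 = 0.520 /M/s)

In this flask the starting material goes two ways: with dissolved gas over free catalyst to product, or with the protic impurity to quenched substrate. By step 4 alone its half-life is 0.082 min, well inside the run, so I counted product per impurity burnt, not per minute. The balance with added ligand left 4.07 mM of the 22 mM free. [Starting material] cancels from the ratio of the two rates, so I defined the exchange rate b as product rate constant times free catalyst times saturation concentration, over quench rate constant: the product won per natural-log unit of [protic impurity] burnt, a selectivity factor with a unit, 9.59 mM.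

The charges of starting material and protic impurity are equal, so once the starting material is gone, the impurity left equals the product, and the ceiling p solves p = b·ln(0.270 M/p). Putting b itself for the impurity left gave 32.0 mM, but that guess was crude. Put back, it gave 20.5 mM, then 24.8 mM; the rounds swung, so I put in their mean and got 23.8 mM.

That assumed saturation, yet the gas starts undissolved. For about 0.752 s I counted quenching as ungassed, burning 0.106 log units by my estimate, which costs 1.01 mM and leaves 22.8 mM. The time is finite, too. Late on, starting material falls at the quench constant times ([protic impurity] + b), so with 32.4 mM as the bracket's end value, integrating gave me an estimate of 2.49 mM still standing. Taking off the share 29.6% of that, I committed to 8.16%.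

Doubling the catalyst frees 13.9 mM, so b becomes 32.7 mM, a factor 3.41, above the factor 2 from alpha; epsilon leaves b and halves the lag, worth 0.505 mM. The same rounds and lag, with the tail dropped, gave me 18.7% for zeta.

The forecast, a little below me on both yields, gave 8.1%, zeta as best and 18.6% after it, beginning from this: “The catalyst is mostly tied up as idle complex”.

The simulation gave 8.07%, with zeta best at 11 percentage points against 5.3 points for alpha and 0.14 points for epsilon, and 18.6% after it.

This flask held 9.2% of its protic impurity at 2.50 min; b times the log of its inverse, less the lag, makes 8.10%. The neighbour with 0.088 M of catalyst frees 50.1 mM, so its b is 118 mM, and the same rounds less the lag give 35.5%. The simulation of that neighbour gave 36.3%.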